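The readings stem from a simulated flask with made-up constants, and the scatter is random.

Temperature first: Sunday's and Friday's runs both stand at 5 °C, so holding them side by side shows what L does with temperature held. Here is what is on the bench and what we must choose between.

| flask | D | J | L | temperature | remark | time |
|---|---|---|---|---|---|---|
| Sunday's | 1 M | 1.1 equiv | 0.57 M | 5 °C | run made earlier |  |
| Tuesday's | 1 M | 1.1 equiv | 0.92 M | 32 °C | run made earlier |  |
| Friday's | 1 M | 1.1 equiv | 1.1 M | 5 °C | run made earlier |  |
| Saturday's | 0.56 M | 1.1 equiv | 0.50 M | 32 °C | run made earlier |  |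
| grey | 0.25 M | 1.10 equiv | 0.500 M | 55 °C |  | 80 min |
| ochre | 1.0 M | 1.10 equiv | 0.500 M | 40 °C |  | 80 min |
| green | 1.0 M | 1.10 equiv | 0.500 M | 10 °C |  | 80 min |
| teal | 0.60 M | 1.10 equiv | 1.50 M | 40 °C |  | 80 min |
| amber | 1.0 M | 0.740 equiv | 1.50 M | 25 °C |  | 80 min |

| run | time / min | X / % |
|---|---|---|
| Sunday's | 120 | 3.2 |
| Sunday's | 240 | 8.7 |
| Sunday's | 360 | 15.1 |
| Sunday's | 480 | 20.9 |
| Tuesday's | 10.0 | 4.4 |
| Tuesday's | 30.0 | 17.2 |
| Tuesday's | 50.0 | 26.5 |
| Tuesday's | 80.0 | 36.5 |
| Friday's | 60.0 | 0.7 |
| Friday's | 180 | 5.1 |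
| Friday's | 300 | 9.7 |
| Friday's | 480 | 16.7 |
| Saturday's | 20.0 | 7.9 |
| Saturday's | 40.0 | 18.6 |
| Saturday's | 60.0 | 25.9 |
| Saturday's | 80.0 | 34.3 |

(each reading ± 0.5 percentage points)

1. the flasks by amount of X, in percent of the D charged, highest first, at 80 min (grey / ochre / green / teal / amber)
2. the same order at 5.0 h (grey / ochre / green / teal / amber)
3. the amount of X, in percent of the D charged of the flask you put first, at 80 min
4. the amount of X, in percent of the D charged of the flask you put last, at 80 min

- on the list of suspects stand: D -> G; J -> Z; G + Z -> X; J + L -> Q; J + X -> E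

Think of J as a tank with two parallel drains: J → Z, and J + L → Q, which at a given L is pseudo-first-order in J. X forms from G + Z, so while G stands near its full charge, the rate of X follows one concentration, that of Z. Let K be the amount of L at which the two drains run equally. Then the share of J that reaches Z is s = K/(K + L), taken at the charged L. We read K from the runs by taking the slopes over the last three readings of each cold run. Friday's slope is 0.761 of Sunday's. If that ratio is the ratio of the two shares, then K = 1.11 M, a rough reading given the scatter.

The quantity we carry is the ceiling C on X, in percent of the D charged: the equivalents of J times s. With L at 0.500 M and 1.10 equiv of J, s is 69.0 % and C is 75.9 %, for ochre and grey alike. Teal gets 46.9 % and amber 31.5 %. So our next run keeps L at 0.500 M rather than 1.50 M, and keeps J at 1.10 equiv rather than 0.740 equiv. It is also run warm, since Sunday's cold flask reached just 20.9 % after 480 min. That recipe is ochre. The ceiling cannot separate ochre from grey, so we call those two a near tie.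

The forecast gave grey > ochre > teal > amber > green at 80 min and ochre > grey > teal > amber > green at 5.0 h, with 66 % (54 % to 76 %) for the first and 4 % (2.5 % to 6.5 %) for the last, reasoning that “Grey is hottest and finishes first”.

The simulation gives ochre > grey > teal > amber > green at 80 min, with ochre at 59.2 % and green at 3.90 %, and ochre > grey > teal > green > amber at 5.0 h. At 5.0 h ochre has 70.3 %, grey 68.1 %, teal 35.8 % and amber 20.2 %, each below its ceiling.

    D → G (k = 0.0650 /s, Ea = 93.0 kJ/mol)
    J → Z (k = 0.00210 /s, Ea = 80.0 kJ/mol)
    G + Z → X (k = 7.40 × 10⁻⁴ /M/s, Ea = 61.0 kJ/mol)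
    J + L → Q (k = 0.00340 /M/s, Ea = 68.0 kJ/mol)
    J + X → E (k = 0.00100 /M/s, Ea = 65.0 kJ/mol)
    (constants at 40 °C)

In ochre at 0.178 min, the half-life of J is 5.5 min by the drain to Z and 7.1 min by the drain to Q, so at that moment Z's drain is the faster and carries 56.3 % of the flow out of J, a split of that moment and not of the whole charge. Both times are short against 80 min, and by then ochre holds J 0 %, L at 30.6 % of its charge, and Q 0.347 M, which is 31.5 % of the J charged.

For a neighbour like ochre but with 2.0 M of L, s is 35.8 % and C is 39.4 %. The computed flask has X 28.7 %, below that ceiling, with G 71.1 % and Z 0.0205 M at 80.0 min.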